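common to all: starting material 0.020 M
- midnight: solid second substrate 0.012 M; free enzyme 4 µM; the very flask that is asked about, followed so far
- noon: solid second substrate 0.024 M; free enzyme 4 µM; run made earlier
- flask: solid second substrate 0.0120 M; free enzyme 4.0 µM; time 12 h

- midnight (time / min: target / %, starting material / %): 80.0: 60.1, 39.3; 180: 59.8, 40.1; 360: 60.3, 39.6; 600: 61.0, 40.2
- noon (time / min: target / %, starting material / %): 5.00: 6.2, 93.8; 15.0: 20.9, 79.6; 25.0: 36.4, 63.2; 40.0: 55.2, 44.6

(scatter of a reading: 0.5 percentage points)

- zeta: change nothing and wait 6.0 h more
- eta: at 12 h add free enzyme, 100% of the amount charged, then wait 6.0 h
- alpha: at 12 h add starting material, 50.0% of the amount charged, then wait 6.0 h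
- delta: at 12 h take out 90% of the target then present, then wait 6.0 h

* target, in percent of the starting material first charged, at 12 h
* the option that brings most further target ("none" if no option brings more than 2 percentage points) (zeta / eta / alpha / delta / none)
* target present, with what was taken out counted in, in percent of the starting material first charged, after zeta
* target present, with what was taken out counted in, in percent of the starting material first charged, after delta

- solid, in amounts per volume of the solution: solid second substrate
- target taken out counts as made
- what was read earlier has a scatter of 0.5 percentage points, one standard deviation
- candidate steps: starting material + free enzyme <-> first complex; first complex -> loaded enzyme + first product; second substrate + loaded enzyme <-> second complex; second complex -> free enzyme + target; solid second substrate <-> second substrate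
- at the start none of the solid second substrate is in solution
- additions bring no volume worth counting

1. By 80.0 min the midnight flask stands still: target reads 60.1% then and 61.0% at 600 min, yet 40.2% of its starting material is still there at that last reading. The noon flask, with its starting material down to 44.6%, goes from 36.4% of target at 25.0 min to 55.2% at 40.0 min. Similar amounts of starting material, and one flask runs while the other stands.

2. I divide target gained by starting material lost across the noon readings, so time drops out: 0.996. That reading fits the listed cycle, where one turn of the enzyme takes one starting material and one second substrate and gives one target.

3. So I reckon a ceiling, the charge of solid second substrate divided by the charge of starting material, which, as long as it stays below the whole charge, is the share of the starting material that can become target: 60.0%. In the midnight flask the solid is the limiting reagent, with less of it charged than of starting material. The ceiling comes from the charges and the plateau of the midnight flask from its readings, and the two meet. For the noon flask the same division gives 120%, more than the whole of its starting material, so there the bound on target is the starting material itself, and the last reading of that flask stands lower.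

4. Waiting, more enzyme, more starting material and taking out target bring no second substrate. I commit to the ceiling at 12 h, and to no option passing 2 percentage points.

5. The forecast says 60% now, 60% after zeta, 60% after delta and best none, since “the second substrate is used up”.

6. The flask gives 60.0% at 12 h, 60.0% after zeta, 60.0% after delta, and best is none.

    starting material + free enzyme ⇌ first complex (K = 55.0 L mol⁻¹, k = 23000 L mol⁻¹ s⁻¹)
    first complex → loaded enzyme + first product (k = 4.60 s⁻¹)
    second substrate + loaded enzyme ⇌ second complex (K = 300 L mol⁻¹, k = 34000 L mol⁻¹ s⁻¹)
    second complex → free enzyme + target (k = 4.00 s⁻¹)
    solid second substrate ⇌ second substrate, rate k5*(cs5 - [second substrate]) while solid is left; crystals form when [second substrate] > cs5 (solubility = 10.0 mM, k = 0.00480 s⁻¹)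

At 720 min the midnight flask holds 100% of its catalyst as loaded enzyme, the resting state, with second substrate at 0 M and solid at 0% of its charge. For a neighbour, the same flask but with 0.150 equiv of solid second substrate, the ceiling reckons to 15.0% instead of 60.0%. At 720 min that neighbour flask stands at 15.0% of target, with 85% of its starting material left.

All runs are calculated from invented constants; scatter was added.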